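Numbering: C1 = ester-bearing alkene carbon, then C2, C3, C4 (fusion CH), C5 (quaternary), C6 (CHCl), C7, C8 (CHOH), C9 (methyl-bearing fusion carbon), C10 (CH carrying formyl C11); ring A = C1, C2, C3, C4, C9, C10; ring B = C4 to C9.
Enabling feature: ring A is a cyclohexene joined to ring B through the trans C4–C9 bond, with the C1 ester next to formyl-bearing C10 and contiguous stereocentres at C4, C9 and C10. Once C1=C2 is shifted to C2=C3, ring A is the retron of a [4+2] union of a C1–C4 dienoate with a C9=C10 enal already linked by C5–C8.
Cuts, in retrosynthetic order: side-chain CH=CH (cross-metathesis), C6–Cl (back to the axial alcohol, then the ketone), C1–C10 and C4–C9 together (intramolecular Diels–Alder), C7–C8 (aldol), C3=C4 (olefination), C5–allyl (alkylation).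
Forward order: the open chain is joined as C5–allyl, then C3=C4, then C7–C8. Rings A and B then arise together in one step. Masking, reduction, chlorination, alkene shift, deprotection and metathesis finish the target.
Stereochemistry: C5 comes from a valine enamine alkylation and C8 from a reagent-controlled boron aldol. C4, C9, C10 (and transient C1) come from alkene geometry, the endo mode and the chair tether biased by C5 and C8. C6 comes from equatorial hydride delivery followed by SN2 inversion, and the side-chain E geometry from metathesis.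

Key step: step 9

Assumption: the sense of induction in steps 2 and 6 follows the accepted models (allylation of the chelated lithio-enamine anti to the isopropyl group with THF as lithium ligand; (S)-carbinols from enals with (+)-Ipc2BCl). The opposite sense is reached by changing the lithium ligand to HMPA or by using (−)-Ipc2BCl, with nothing else altered.

Step 1
Reactants: 1 ethyl 2-methylacetoacetate (racemic); 2 L-valine tert-butyl ester (free base)
Product: 3 valine enamino ester, ethyl (Z)-3-{[(2S)-1-tert-butoxy-3-methyl-1-oxobutan-2-yl]amino}-2-methylbut-2-enoate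
Conditions: BF3·OEt2 (cat.), toluene, reflux, Dean–Stark trap
Reagents that add atoms: none
Why: Acid-catalysed condensation of a β-keto ester with a primary amine under azeotropic water removal gives the hydrogen-bonded (Z)-enamino ester, which erases the labile stereocentre of racemic 1 and attaches the auxiliary without forming a new stereocentre.

Step 2
Reactants: 3 valine enamino ester; 4 allyl bromide
Product: 7 ethyl (R)-2-acetyl-2-methylpent-4-enoate, via lithio-enamine 5 (not isolated), via allylated imine 6 (not isolated)
Conditions: LiN(i-Pr)2, toluene, −78 °C; THF (2 equiv), 4, −78 to −40 °C; then 1 M aq HCl, 0 °C to rt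
Reagents that add atoms: water, O
Why: Auxiliary-controlled metalloenamine alkylation: lithium is held by the nitrogen and the ester carbonyls, the isopropyl group covers one face of the planar aza-enolate, allyl bromide enters from the other face to set quaternary (R)-C5, and mild acid hydrolysis of the imine releases the keto ester and the recoverable amino ester.

Step 3
Reactants: 7 ethyl (R)-2-acetyl-2-methylpent-4-enoate
Product: 8 (2S)-2-methyl-2-(prop-2-en-1-yl)butane-1,3-diol (both C3 epimers)
Conditions: LiAlH4, Et2O, 0 °C to rt
Reagents that add atoms: none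
Why: Exhaustive hydride reduction of ester and ketone removes any need to differentiate them; the new carbinol centre forms as a mixture that the next step erases, and quaternary C5 cannot epimerise.

Step 4
Reactants: 8 (2S)-2-methyl-2-(prop-2-en-1-yl)butane-1,3-diol
Product: 9 (S)-2-acetyl-2-methylpent-4-enal
Conditions: Dess–Martin periodinane (2.5 equiv), CH2Cl2, 0 °C to rt; used without prolonged concentration
Reagents that add atoms: none
Why: Double Dess–Martin oxidation restores the C6 ketone and brings C4 to the aldehyde level under neutral, non-nucleophilic conditions that spare a non-enolisable but deformylation-prone β-keto aldehyde.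

Step 5
Reactants: 9 (S)-2-acetyl-2-methylpent-4-enal; 10 methyl (E)-4-(dimethoxyphosphoryl)but-2-enoate
Product: 12 methyl (2E,4E,6S)-6-acetyl-6-methylnona-2,4,8-trienoate, via lithiated phosphonate 11 (not isolated)
Conditions: 10, LiN(SiMe3)2, THF, −78 °C; then 9, −78 to 0 °C
Reagents that add atoms: none
Why: Vinylogous Horner–Wadsworth–Emmons olefination: the stabilised phosphonate anion adds to the aldehyde far faster than to the hindered methyl ketone, the α-quaternary aldehyde enforces E geometry at the new C3=C4 bond, and no stereocentre is formed or endangered.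

Step 6
Reactants: 12 methyl (2E,4E,6S)-6-acetyl-6-methylnona-2,4,8-trienoate; 13 (E)-4,4-dimethoxy-2-methylbut-2-enal
Product: 16 methyl (2E,4E,6S,9S,10E)-9-hydroxy-12,12-dimethoxy-6,10-dimethyl-7-oxo-6-(prop-2-en-1-yl)dodeca-2,4,10-trienoate, via boron enolate 14 (not isolated), via boron aldolate 15 (not isolated)
Conditions: (+)-Ipc2BCl, Et3N, Et2O, 0 °C; then 13, −78 to −20 °C; H2O2, MeOH, pH 7 buffer, 0 °C
Reagents that add atoms: none
Why: Reagent-controlled boron aldol reaction: 12 can be enolised only at its methyl group because C5 is quaternary, and the isopinocampheyl ligands direct the enolate to the Si face of enal 13 through a cyclic transition state, which sets (S)-C8, the minor C8 epimer being a diastereomer that chromatography removes.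

Step 7
Reactants: 16 aldol adduct
Product: 17 methyl (2E,4E,6S,9S,10E)-9-(tert-butyldimethylsilyloxy)-12,12-dimethoxy-6,10-dimethyl-7-oxo-6-(prop-2-en-1-yl)dodeca-2,4,10-trienoate
Conditions: TBSCl, imidazole, DMF, rt
Reagents that add atoms: tert-butyldimethylsilyl chloride, CC(C)(C)[Si](C)(C)Cl
Why: Standard silylation of a secondary allylic alcohol under weakly basic conditions that provoke neither retro-aldol cleavage nor β-elimination installs the bulky, non-chelating group that later biases the cycloaddition, and no stereocentre is touched.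

Step 8
Reactants: 17 silylated acetal
Product: 18 methyl (2E,4E,6S,9S,10E)-9-(tert-butyldimethylsilyloxy)-6,10-dimethyl-7,12-dioxo-6-(prop-2-en-1-yl)dodeca-2,4,10-trienoate
Conditions: PPTS (cat.), acetone–H2O, rt
Reagents that add atoms: water, O
Why: Acid-catalysed hydrolysis of an allylic dimethyl acetal, which ionises through a conjugated oxocarbenium ion far faster than the hindered secondary silyl ether is cleaved, releases the (E)-enal without touching C5 or C8.

Step 9
Reactants: 18 dienoate–enal
Product: 19 trans-decalin cycloadduct (C2=C3 alkene; C6 ketone; axial C8 silyl ether; equatorial C10 formyl cis to the C9 methyl and to the C1 ester)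
Conditions: Me2AlCl (1.2 equiv), CH2Cl2 (0.01 M), −78 to 0 °C
Reagents that add atoms: none
Why: Me2AlCl binds the formyl oxygen of 18, lowers the LUMO of the C9=C10 enal and triggers a concerted, asynchronous [4+2] cycloaddition in which the δ-carbon C4 of the dienoate bonds to the β-carbon C9 slightly ahead of C1 to C10, the electronically matched "ortho" pairing; the closest known reaction type is the Lewis acid-promoted type 1 intramolecular Diels–Alder reaction of 1,7,9-decatrienes that carry a terminal carbonyl on the dienophile. Ring A closes as the six-membered cyclohexene of the suprafacial [4π+2π] event (C1–C10 and C4–C9 formed, C2=C3 left behind), and ring B closes in the same event as a six-membered carbocycle because the four-atom tether C5–C8 folds into a chair between C4 and C9. The (E,E)-diene geometry fixes C1 relative to C4 (ester and C5 cis on ring A), the (E)-enal geometry fixes C9 relative to C10 (methyl and formyl cis), and the endo-formyl, exo-tether arrangement, favoured by secondary overlap of the aluminium-bound carbonyl, relates the two pairs and gives the trans C4–C9 fusion. The absolute sense follows from C5 and C8: in the preferred chair the C8 silyloxy group is axial, antiperiplanar to the C9 methyl and free of a syn-axial partner at trigonal C6, and the C5 methyl rather than the allyl chain takes the axial site that faces the C9 methyl. The step needs rate (both partners are electron-poor), endo selectivity and facial selectivity; the first is supplied by intramolecularity, by compression at quaternary C5 (Thorpe–Ingold effect) and by selective complexation of the most basic and least hindered carbonyl, the other two by the low temperature that the Lewis acid permits. The allyl group, the hindered C6 ketone and the silyl ether are spectators.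

Step 10
Reactants: 19 trans-decalin cycloadduct
Product: 20 C11 dimethyl acetal of the cycloadduct
Conditions: HC(OMe)3, PPTS (cat.), MeOH, rt
Reagents that add atoms: trimethyl orthoformate, COC(OC)OC
Why: Chemoselective acid-catalysed acetalisation with orthoformate as dehydrating methoxy donor: the aldehyde reacts while the C6 ketone next to quaternary C5 stays free, and the equatorial C10 substituent is already the more stable epimer and so is not at risk.

Step 11
Reactants: 20 keto acetal
Product: 21 axial (6R)-alcohol
Conditions: LiBH(s-Bu)3, THF, −78 °C; then H2O2, pH 7 buffer, 0 °C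
Reagents that add atoms: none
Why: Ketone reduction with a bulky trialkylborohydride: the axial approach to C6 is closed by the syn-axial C8 silyloxy group, so hydride arrives along the equatorial trajectory and gives the axial (6R)-alcohol, while ester, acetal and alkenes are inert at −78 °C and the buffered work-up discourages silyl migration.

Step 12
Reactants: 21 axial (6R)-alcohol
Product: 23 equatorial (6S)-chloride, via alkoxyphosphonium chloride 22 (not isolated)
Conditions: PPh3, CCl4, MeCN, 70 °C
Reagents that add atoms: carbon tetrachloride, ClC(Cl)(Cl)Cl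
Why: Appel reaction: the axial hydroxyl is activated as its oxyphosphonium ion and displaced by chloride from the rear (SN2, inversion) to give the equatorial (6S)-chloride, this reagent pair being the one known to substitute neopentyl-type alcohols without skeletal rearrangement, in a neutral medium that leaves acetal, silyl ether, ester and alkenes intact.

Step 13
Reactants: 23 equatorial (6S)-chloride
Product: 24 conjugated ester (C1=C2)
Conditions: DBU, toluene, 80 °C
Reagents that add atoms: none
Why: Base-mediated isomerisation of a β,γ- to an α,β-unsaturated ester through the extended dienolate: DBU removes the doubly activated C1–H and reprotonation at C3 gives the more stable trisubstituted enoate, erasing C1 as planned, while C10–H is not acidic with the formyl group masked and the equatorial chloride has no antiperiplanar hydrogen for E2.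

Step 14
Reactants: 24 conjugated ester
Product: 25 allyl hydroxy aldehyde
Conditions: 48% aq HF, MeCN, 0 °C to rt
Reagents that add atoms: water, O
Why: Global acidic deprotection: fluoride-assisted Si–O cleavage and acetal hydrolysis proceed in the same medium, and the absence of base keeps C10 from epimerising and the alkene from moving to C1=C10.

Step 15
Reactants: 25 allyl hydroxy aldehyde; 26 2-methylbut-3-en-2-ol
Product: 27 target CNP0167913.1
Conditions: 26 (10 equiv), second-generation Grubbs catalyst RuCl2(=CHPh)(PCy3)(H2IMes) (5 mol %), CH2Cl2, 40 °C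
Reagents that add atoms: none
Why: Olefin cross-metathesis between a type 1 terminal alkene and an unprotected tertiary allylic alcohol (type 2 partner) is selective for the cross product and, for steric reasons, for the E alkene; the trisubstituted enoate is inert, and the neutral conditions tolerate aldehyde, chloride and free alcohols, so the acid-sensitive tertiary allylic alcohol appears only in the last step.

Compound list
1 | ethyl 2-methylacetoacetate (racemic) | CCOC(=O)C(C)C(C)=O | starting material
2 | L-valine tert-butyl ester | CC(C)[C@H](N)C(=O)OC(C)(C)C | starting material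
3 | valine enamino ester, ethyl (Z)-3-{[(2S)-1-tert-butoxy-3-methyl-1-oxobutan-2-yl]amino}-2-methylbut-2-enoate | CCOC(=O)/C(C)=C(/C)N[C@@H](C(C)C)C(=O)OC(C)(C)C | intermediate
4 | allyl bromide | C=CCBr | starting material
5 | lithio-enamine (lithium aza-enolate of 3) | [Li+].CCOC(=O)/C(C)=C(/C)[N-][C@@H](C(C)C)C(=O)OC(C)(C)C | intermediate
6 | allylated imine, (R) at the new quaternary carbon | CCOC(=O)[C@](C)(CC=C)C(C)=N[C@@H](C(C)C)C(=O)OC(C)(C)C | intermediate
7 | ethyl (R)-2-acetyl-2-methylpent-4-enoate | CCOC(=O)[C@](C)(CC=C)C(C)=O | intermediate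
8 | (2S)-2-methyl-2-(prop-2-en-1-yl)butane-1,3-diol, both C3 epimers | OC[C@](C)(CC=C)C(C)O | intermediate
9 | (S)-2-acetyl-2-methylpent-4-enal | O=C[C@](C)(CC=C)C(C)=O | intermediate
10 | methyl (E)-4-(dimethoxyphosphoryl)but-2-enoate | COC(=O)/C=C/CP(=O)(OC)OC | starting material
11 | lithiated phosphonate (lithium salt of 10) | [Li+].COC(=O)/C=C/[CH-]P(=O)(OC)OC | intermediate
12 | methyl (2E,4E,6S)-6-acetyl-6-methylnona-2,4,8-trienoate | COC(=O)/C=C/C=C/[C@](C)(CC=C)C(C)=O | intermediate
13 | (E)-4,4-dimethoxy-2-methylbut-2-enal | COC(OC)/C=C(\C)C=O | starting material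
14 | boron enolate (diisopinocampheylboron enolate of 12) | COC(=O)/C=C/C=C/[C@](C)(CC=C)C(=C)OB([C@H]1C[C@H]2C[C@@H]([C@@H]1C)C2(C)C)[C@H]1C[C@H]2C[C@@H]([C@@H]1C)C2(C)C | intermediate
15 | boron aldolate (O-diisopinocampheylboryl derivative of 16) | COC(=O)/C=C/C=C/[C@](C)(CC=C)C(=O)C[C@H](OB([C@H]1C[C@H]2C[C@@H]([C@@H]1C)C2(C)C)[C@H]1C[C@H]2C[C@@H]([C@@H]1C)C2(C)C)/C(C)=C/C(OC)OC | intermediate
16 | aldol adduct, methyl (2E,4E,6S,9S,10E)-9-hydroxy-12,12-dimethoxy-6,10-dimethyl-7-oxo-6-(prop-2-en-1-yl)dodeca-2,4,10-trienoate | COC(=O)/C=C/C=C/[C@](C)(CC=C)C(=O)C[C@H](O)/C(C)=C/C(OC)OC | intermediate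
17 | silylated acetal, methyl (2E,4E,6S,9S,10E)-9-(tert-butyldimethylsilyloxy)-12,12-dimethoxy-6,10-dimethyl-7-oxo-6-(prop-2-en-1-yl)dodeca-2,4,10-trienoate | COC(=O)/C=C/C=C/[C@](C)(CC=C)C(=O)C[C@H](O[Si](C)(C)C(C)(C)C)/C(C)=C/C(OC)OC | intermediate
18 | dienoate–enal, methyl (2E,4E,6S,9S,10E)-9-(tert-butyldimethylsilyloxy)-6,10-dimethyl-7,12-dioxo-6-(prop-2-en-1-yl)dodeca-2,4,10-trienoate | COC(=O)/C=C/C=C/[C@](C)(CC=C)C(=O)C[C@H](O[Si](C)(C)C(C)(C)C)/C(C)=C/C=O | intermediate
19 | trans-decalin cycloadduct, methyl (1S,2S,4aR,5S,8S,8aS)-8-(tert-butyldimethylsilyloxy)-1-formyl-5,8a-dimethyl-6-oxo-5-(prop-2-en-1-yl)-1,2,4a,5,6,7,8,8a-octahydronaphthalene-2-carboxylate | COC(=O)[C@H]1C=C[C@H]2[C@](C)(CC=C)C(=O)C[C@H](O[Si](C)(C)C(C)(C)C)[C@]2(C)[C@H]1C=O | intermediate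
20 | keto acetal, methyl (1S,2S,4aR,5S,8S,8aS)-8-(tert-butyldimethylsilyloxy)-1-(dimethoxymethyl)-5,8a-dimethyl-6-oxo-5-(prop-2-en-1-yl)-1,2,4a,5,6,7,8,8a-octahydronaphthalene-2-carboxylate | COC(=O)[C@H]1C=C[C@H]2[C@](C)(CC=C)C(=O)C[C@H](O[Si](C)(C)C(C)(C)C)[C@]2(C)[C@H]1C(OC)OC | intermediate
21 | axial alcohol, methyl (1S,2S,4aS,5S,6R,8S,8aS)-8-(tert-butyldimethylsilyloxy)-1-(dimethoxymethyl)-6-hydroxy-5,8a-dimethyl-5-(prop-2-en-1-yl)-1,2,4a,5,6,7,8,8a-octahydronaphthalene-2-carboxylate | COC(=O)[C@H]1C=C[C@H]2[C@](C)(CC=C)[C@H](O)C[C@H](O[Si](C)(C)C(C)(C)C)[C@]2(C)[C@H]1C(OC)OC | intermediate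
22 | alkoxyphosphonium chloride (O-triphenylphosphonio derivative of 21) | COC(=O)[C@H]1C=C[C@H]2[C@](C)(CC=C)[C@H](O[P+](c3ccccc3)(c3ccccc3)c3ccccc3)C[C@H](O[Si](C)(C)C(C)(C)C)[C@]2(C)[C@H]1C(OC)OC.[Cl-] | intermediate
23 | equatorial chloride, methyl (1S,2S,4aR,5S,6S,8S,8aS)-8-(tert-butyldimethylsilyloxy)-6-chloro-1-(dimethoxymethyl)-5,8a-dimethyl-5-(prop-2-en-1-yl)-1,2,4a,5,6,7,8,8a-octahydronaphthalene-2-carboxylate | COC(=O)[C@H]1C=C[C@H]2[C@](C)(CC=C)[C@@H](Cl)C[C@H](O[Si](C)(C)C(C)(C)C)[C@]2(C)[C@H]1C(OC)OC | intermediate
24 | conjugated ester, methyl (1R,4aR,5S,6S,8S,8aS)-8-(tert-butyldimethylsilyloxy)-6-chloro-1-(dimethoxymethyl)-5,8a-dimethyl-5-(prop-2-en-1-yl)-1,4,4a,5,6,7,8,8a-octahydronaphthalene-2-carboxylate | COC(=O)C1=CC[C@H]2[C@](C)(CC=C)[C@@H](Cl)C[C@H](O[Si](C)(C)C(C)(C)C)[C@]2(C)[C@H]1C(OC)OC | intermediate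
25 | allyl hydroxy aldehyde, methyl (1R,4aR,5S,6S,8S,8aS)-6-chloro-1-formyl-8-hydroxy-5,8a-dimethyl-5-(prop-2-en-1-yl)-1,4,4a,5,6,7,8,8a-octahydronaphthalene-2-carboxylate | COC(=O)C1=CC[C@H]2[C@](C)(CC=C)[C@@H](Cl)C[C@H](O)[C@]2(C)[C@H]1C=O | intermediate
26 | 2-methylbut-3-en-2-ol | C=CC(C)(C)O | starting material
27 | CNP0167913.1, methyl (1R,4aR,5S,6S,8S,8aS)-6-chloro-1-formyl-8-hydroxy-5-[(E)-4-hydroxy-4-methylpent-2-en-1-yl]-5,8a-dimethyl-1,4,4a,5,6,7,8,8a-octahydronaphthalene-2-carboxylate | COC(=O)C1=CC[C@H]2[C@](C)(C/C=C/C(C)(C)O)[C@@H](Cl)C[C@H](O)[C@]2(C)[C@H]1C=O | target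

Total step count: 15. Longest linear sequence: 15 steps (1 to 27).

Steps most likely to fail

Step 9.
- **Risk:** Cycloaddition between two electron-poor partners may be slower than Lewis acid-induced β-elimination of the C8 silyloxy group next to the C6 ketone. Endo and facial discrimination may also erode if the temperature has to be raised.
- **Fallback:** An ionic Diels–Alder reaction across the same two bonds, setting out from acetal 17. Catalytic Me3SiOTf with 2,6-di-tert-butylpyridine in CH2Cl2 at −78 °C ionises the allylic acetal to the 1-methoxyallyl cation triflate F1, a much stronger dienophile than the aluminium-bound enal. This cation closes C1–C10 and C4–C9 to the ring-closed oxocarbenium triflate F2. Capture by the Me3SiOMe released in the ionisation gives acetal 20, where the route is rejoined with steps 8 to 10 bypassed.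

Step 12.
- **Risk:** Rear-side attack at neopentyl C6, flanked by the axial C5 methyl, may be outrun by anti elimination toward C7 or by a 1,2-shift of the antiperiplanar C5 methyl.
- **Fallback:** A radical deoxychlorination, which needs no rear-side access, setting out from alcohol 21. Acylation with methyl chlorooxoacetate (Et3N, DMAP, CH2Cl2) gives the C6 methyl oxalate F3. One equivalent of aqueous CsOH in THF saponifies the much more reactive oxalate methyl ester to the cesium oxalate F4. Visible-light photoredox oxidation ([Ir(dF(CF3)ppy)2(dtbbpy)]PF6, blue LED) in the presence of ethyl trichloroacetate then expels carbon dioxide. A chlorine atom is delivered to the C6 radical on the face away from the syn-axial C8 silyloxy group, which should return the route to chloride 23.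

Step 6.
- **Risk:** Face selection by isopinocampheyl ligands is only moderate for methyl ketones and may drop further next to bulky C5. The remote C8 epimers may also resist chromatographic separation.

Further compounds
F1 | step 9 | 1-methoxyallyl cation triflate derived from 17 | COC(=O)/C=C/C=C/[C@](C)(CC=C)C(=O)C[C@H](O[Si](C)(C)C(C)(C)C)/C(C)=C/C=[O+]C.[O-]S(=O)(=O)C(F)(F)F
F2 | step 9 | ring-closed oxocarbenium triflate (O-methyl oxocarbenium form of 19) | COC(=O)[C@H]1C=C[C@H]2[C@](C)(CC=C)C(=O)C[C@H](O[Si](C)(C)C(C)(C)C)[C@]2(C)[C@H]1C=[O+]C.[O-]S(=O)(=O)C(F)(F)F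
F3 | step 12 | C6 methyl oxalate of 21 | COC(=O)[C@H]1C=C[C@H]2[C@](C)(CC=C)[C@H](OC(=O)C(=O)OC)C[C@H](O[Si](C)(C)C(C)(C)C)[C@]2(C)[C@H]1C(OC)OC
F4 | step 12 | cesium oxalate of 21 | [Cs+].COC(=O)[C@H]1C=C[C@H]2[C@](C)(CC=C)[C@H](OC(=O)C(=O)[O-])C[C@H](O[Si](C)(C)C(C)(C)C)[C@]2(C)[C@H]1C(OC)OC
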